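At early times, at a fixed small conversion, I ask how the rate of making product in this flask answers to the catalyst charged. The working picture has three steps: starting material and catalyst give intermediate; partner, catalyst and intermediate give product; and catalyst pairs reversibly with added ligand to form the idle complex.

in all of them: starting material 0.010 M; catalyst 0.26 mM; added ligand 0.68 mM

| flask | partner | remark |
|---|---|---|
| cedar | 0.0080 M | run made earlier |
| elm | 0.018 M | run made earlier |
| flask | 0.0120 M |  |

| run | time / min | product / % | starting material / % |
|---|---|---|---|
| cedar | 8.00 | 1.5 | 57.2 |
| cedar | 20.0 | 6.1 | 24.4 |
| cedar | 40.0 | 15.4 | 5.4 |
| cedar | 90.0 | 33.8 | 0 |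
| elm | 8.00 | 3.1 | 56.6 |
| elm | 20.0 | 13.3 | 24.8 |
| elm | 40.0 | 32.2 | 6.2 |
| elm | 90.0 | 62.8 | 0.5 |

(scatter of a reading: 0.5 percentage points)

- the numbers in the tables scatter with a standard deviation of 0.5 percentage points
- what may be going on: starting material + catalyst -> catalyst + intermediate; partner + catalyst + intermediate -> catalyst + product; catalyst + added ligand <-> idle complex
- no earlier run changes the charge of catalyst; that part of a forecast is a guess

- apparent order in catalyst when 5.0% of the starting material are converted (percent change of the rate of making product for one percent more catalyst charged)

I read the starting-material columns first. At 20.0 min, cedar has 24.4% and elm 24.8%, though elm was charged with more partner. Cedar loses starting material at 0.0698 min⁻¹ up to 8.00 min and 0.0710 min⁻¹ over the next stretch. This is a pseudo-first-order decay, so I take free catalyst as steady.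

The product columns differ: at 40.0 min, elm has 2.09 times cedar's product, with 2.25 times its partner.

Across the columns, cedar at 8.00 min has 1.5% product, less than the 42.8% of starting material gone. Early in cedar, then, nearly all of the converted material stands as intermediate. I therefore take a fixed small conversion to mean about the same intermediate at a changed catalyst charge, and the rate of making product then follows free catalyst.

Let n be the order in catalyst, f the free share of catalyst, b its idle share, and ℓ the free share of added ligand. With the ligand charge held fixed, the pairing balance makes n the reciprocal of f + bℓ. With b at zero, n is 1. As b approaches full, n approaches the tight-binding order n_t, the ligand charge over the ligand charge minus the catalyst charge, 1.62. These runs do not give the binding strength, so I commit to that bracket and its middle, 1.31.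

The forecast says “I guess in between” and gives 1.25, lower than my middle.

The flask gives 1.4, from these steps:

    starting material + catalyst → catalyst + intermediate (k = 2700 L mol⁻¹ min⁻¹)
    partner + catalyst + intermediate → catalyst + product (k = 35000 L² mol⁻² min⁻¹)
    catalyst + added ligand ⇌ idle complex, settled at all times (K = 20000 L mol⁻¹)

That is more than the forecast. At 8.00 min, and again at 80.0 min, the flask holds 10.1% of its catalyst free and 89.9% as idle complex, with 65.6% of the added ligand free. The sum f + bℓ at those times is 0.691, and its reciprocal, 1.45, stands below n_t, which is 1.62.

The runs were computed for substances that don't exist, noise included.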